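Per molar squared and per hour is the unit of the rate constant here, for the step of the left-handed substrate joins reagent, free catalyst and substrate.

| setting | maple | elm | flask |
|---|---|---|---|
| left-handed substrate | 0.14 M | 0.22 M | 0.10 M |
| right-handed substrate | 0.14 M | 0.22 M | 0.10 M |
| reagent | 2.5 equiv | 2.5 equiv | 2.50 equiv |
| free catalyst | 10 mol% | 10 mol% | 10 mol% |
| precatalyst | 1.5 mol% | 1.5 mol% | 1.5 mol% |
| remark | run made earlier | run made earlier |  |
| time |  |  | 15 h |

| run | time / h | left-handed substrate / % | left-handed product / % |
|---|---|---|---|
| maple | 1.33 | 47.2 | 4.6 |
| maple | 4.00 | 39.9 | 7.9 |
| maple | 6.00 | 38.3 | 12.7 |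
| maple | 10.0 | 31.8 | 19.6 |
| maple | 15.0 | 26.4 | 23.5 |
| maple | 20.0 | 23.6 | 25.5 |
| elm | 1.33 | 43.9 | 7.0 |
| elm | 4.00 | 30.9 | 18.9 |
| elm | 6.00 | 26.5 | 24.3 |
| elm | 10.0 | 19.2 | 30.9 |
| elm | 15.0 | 13.4 | 35.5 |
| elm | 20.0 | 11.4 | 38.5 |

(readings scatter by 1 percentage point)

- the state of affairs at 15 h: stopped, and by what, or still going (all of the left-handed substrate has reacted / the reagent has run out first / it is still moving / forward and back rates have come level / no working catalyst is left)
- share of the left-handed substrate and right-handed substrate together used up at 15 h
- left-handed product at 15 h, in percent of the left-handed substrate and right-handed substrate together charged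
- right-handed substrate at 15 h, in percent of the left-handed substrate and right-handed substrate together charged

- free catalyst is single-handed; left-handed substrate and right-handed substrate are mirror images of each other, charged as a racemate, each of them at the stated concentration
- steps thought possible: reagent + free catalyst + left-handed substrate -> free catalyst + left-handed product; 2 racemization catalyst <-> resting dimer; reagent + free catalyst + right-handed substrate -> free catalyst + right-handed product; free catalyst -> spent catalyst; left-handed substrate + racemization catalyst <-> right-handed substrate + racemization catalyst; precatalyst -> racemization catalyst
- the reaction counts as stopped when no species that holds the left-handed substrate and right-handed substrate together changes by six tenths of a point or more over the second half of the time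

In the maple run, left-handed substrate plus left-handed product stands at 49.1% of the charge at 20.0 h, and in the elm run at 49.9%. Within the scatter, then, no net feed from the right-handed substrate shows, and the left-handed substrate can be treated as simply consumed, at a rate k·c(reagent)·c(free catalyst)·c(left-handed substrate). With c(reagent) and c(free catalyst) held at their charges, this is a pseudo-first-order decay. Each run's reading at 15.0 h gives k as the natural logarithm of the left-handed substrate charged over the left-handed substrate read, divided by both concentrations and the time:

k(maple) = 8.69 M⁻² h⁻¹

k(elm) = 7.25 M⁻² h⁻¹

The maple value serves, as that run is the more dilute. The new flask holds c(reagent) = 0.250 M and c(free catalyst) = 0.0100 M. The natural logarithm of 2, over k and these two concentrations, is the mean half-life of the left-handed substrate: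

t½ = 31.9 h

My reckoning for 15 h is therefore:

left-handed substrate = 36.1%

left-handed product = 13.9%

The reagent charge exceeds both substrates together, and over the second half of the time the left-handed substrate still falls 6.4 percentage points, so the flask is reckoned still moving. The right-handed substrate was never read, so it is bracketed: from 36.1%, at the left-handed pace, up to its full charge, unreacted. Conversion is then reckoned to lie between 13.9% and 27.8%.

The forecast says it is still moving, with conversion 18%, left-handed product 15% and right-handed substrate 47%, and it notes that “the right-handed substrate was never measured, so this is the main uncertainty”.

In the flask it is still moving, with conversion 23.2%, left-handed product 14.8% and right-handed substrate 41.5%.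

    reagent + free catalyst + left-handed substrate → free catalyst + left-handed product (k = 0.00340 M⁻² s⁻¹)
    2 racemization catalyst ⇌ resting dimer, settled at all times (K = 39.0 M⁻¹)
    reagent + free catalyst + right-handed substrate → free catalyst + right-handed product (k = 0.00180 M⁻² s⁻¹)
    free catalyst → spent catalyst (k = 6.30 × 10⁻⁶ s⁻¹)
    left-handed substrate + racemization catalyst ⇌ right-handed substrate + racemization catalyst, rate k5*[racemization catalyst]*[left-handed substrate] forward; the back reaction follows from the equilibrium constant (k = 0.00140 M⁻¹ s⁻¹)
    precatalyst → racemization catalyst (k = 3.40 × 10⁻⁶ s⁻¹)

In this flask the half-life of left-handed substrate by its own step is 28 h at 5.85 h and 39 h at 15.0 h, either side of the reckoned 31.9 h, while by the racemization step alone the two substrates relax into each other with a half-life of 11.6 d, long against the 15 h of the flask. This is kinetic, not thermodynamic, control: the flask holds 35.3% left-handed and 41.5% right-handed substrate at 15.0 h. For a neighbour flask, the same but with 10.0 equiv of reagent, the same k gives t½ = 7.98 h and 13.6% left-handed substrate, and that neighbour flask holds 12.0% at 15.0 h.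

All runs are simulated with constants of no real substance, noise included.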